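## Retrosynthetic overview
1. 20 ⇒ lactol 15 (Wittig plus saponification builds the C5 side chain and frees C6–OH) ⇒ ester-lactone 14 (DIBAL-H) ⇒ enol triflate 11 + hept-1-yne (Suzuki coupling, C1–C1′ bond).
2. 11 ⇒ cyclohexadiene 10 (OsO4; C3/C4 cis-diol delivered anti to the lactone).
3. 10 ⇒ cyclopentenone-lactone 7 + ethyl diazoacetate: one-carbon ring expansion by a 1,2-shift of the alkenyl carbon C3. The inserted carbon is C2 and it carries the future CH2OH carbon.
4. 7 ⇒ keto acid 4 (C6–O by iodination and invertive lactonisation) ⇒ (1S,4S)-norbornenone 1 (Baeyer–Villiger ring expansion, opening, oxidation).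
5. Ring order: cyclopentene (from 1) → cis-fused γ-lactone → six-membered carbocycle by ring expansion → lactone opened last.

Numbering used below follows the target ring: C1 (heptenyl), C2 (CH2OH), C3–OH, C4–OH, C5 (side chain), C6–OH. The five-membered precursors contain C1, C3, C4, C5 and C6.

Assumption: 1 is bought as the single (1S,4S) enantiomer; if only the racemate is in stock, it is resolved by known methods.

## Route

Step 1
Reactants: 1 (1S,4S)-bicyclo[2.2.1]hept-5-en-2-one
Product: 3 2-[(1S,4S)-4-hydroxycyclopent-2-en-1-yl]acetic acid, via bridged lactone 2 (not isolated)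
Conditions: 30% H2O2, NaOH, H2O/Et2O, 0–5 °C; 1 M HCl to pH 3, 0 °C
Reagents that add atoms: hydrogen peroxide OO; sodium hydroxide [Na+].[OH-]
Why: Baeyer–Villiger oxidation in which the more substituted allylic bridgehead migrates to oxygen with retention, and hydroxide opens the strained lactone in the same flask; the alkene is untouched by alkaline peroxide, and the C5 stereocentre is carried over unchanged from 1.

Step 2
Reactants: 3 2-[(1S,4S)-4-hydroxycyclopent-2-en-1-yl]acetic acid
Product: 4 2-[(1S)-4-oxocyclopent-2-en-1-yl]acetic acid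
Conditions: Dess–Martin periodinane, CH2Cl2, 0 °C → rt
Reagents that add atoms: none
Why: Dess–Martin oxidation of a secondary allylic alcohol under near-neutral conditions tolerates the free acid and does not enolise the γ-stereocentre C5.

Step 3
Reactants: 4 2-[(1S)-4-oxocyclopent-2-en-1-yl]acetic acid
Product: 7 (3aS,6aS)-3,3a-dihydro-2H-cyclopenta[b]furan-2,6(6aH)-dione, via bis-silyl dienol ether 5 (not isolated), via trans-iodo acid 6 (not isolated)
Conditions: TMSCl, LiHMDS (2.2 equiv), THF, −78 °C; NIS, −78 → −20 °C; sat. aq NaHCO3, 0 °C → rt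
Reagents that add atoms: none
Why: Kinetic α′-silylation of the enone followed by α′-iodination puts iodine on C6 anti to the C5 arm, and the liberated carboxylate displaces it by intramolecular SN2 (5-exo-tet) with inversion; C6–O therefore ends cis to the arm (only the cis-fused bicycle can form), iodide exchange funnels any cis-iodide to the same lactone, and working below −20 °C suppresses the 1,5-H shift of cyclopentadiene 5.

Step 4
Reactants: 7 (3aS,6aS)-3,3a-dihydro-2H-cyclopenta[b]furan-2,6(6aH)-dione; 8 ethyl diazoacetate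
Product: 10 ethyl (3aS,7aS)-2-oxo-7-(trifluoromethylsulfonyloxy)-2,3,3a,7a-tetrahydro-1-benzofuran-6-carboxylate, via enol keto ester 9 (not isolated)
Conditions: BF3·OEt2 (1.1 equiv), CH2Cl2, −20 → 0 °C; then iPr2NEt, Tf2O, −78 °C
Reagents that add atoms: trifluoromethanesulfonic anhydride O=S(=O)(OS(=O)(=O)C(F)(F)F)C(F)(F)F
Why: Proposed new method: BF3 activates the ketone (made more electrophilic by the α′-acyloxy group), and the diazo carbon of 8 adds 1,2 to give a β-oxido diazonium betaine; N2 then leaves in concert with a 1,2-shift in which the sp2 carbon C3 (the best migrating group in diazoacetate homologations) moves in preference to C6, whose migration is retarded by its electron-withdrawing acyloxy substituent just as by an α-halogen; this gives the six-membered β-keto ester 9 as its H-bonded dienol, which is O-triflated in the same flask before it can lose the C6 carboxylate and aromatise; C5 and C6 are not touched; the closest known reaction type is the Tiffeneau–Demjanov-type (Büchner–Curtius–Schlotterbeck) Lewis-acid ring expansion of cycloalkanones and simple enones with diazoacetates, and the new elements are the α′-acyloxy-cyclopentenone substrate class and the in-flask capture as a dienyl triflate.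

Step 5
Reactants: 10 ethyl (3aS,7aS)-2-oxo-7-(trifluoromethylsulfonyloxy)-2,3,3a,7a-tetrahydro-1-benzofuran-6-carboxylate
Product: 11 ethyl (3aS,4S,5R,7aS)-4,5-dihydroxy-2-oxo-7-(trifluoromethylsulfonyloxy)-2,3,3a,4,5,7a-hexahydro-1-benzofuran-6-carboxylate
Conditions: OsO4 (2 mol %), NMO, citric acid, tBuOH/H2O, 0 °C → rt
Reagents that add atoms: N-methylmorpholine N-oxide C[N+]1([O-])CCOCC1 (oxygen passed on through OsO4); water O
Why: Catalytic OsO4/NMO syn-dihydroxylation takes the only electron-rich cis-disubstituted alkene (the C1=C2 bond is tetrasubstituted and carries OTf and ester) from the convex face anti to the C5 arm and the lactone; this sets C3 and C4 as the cis-diol trans to the arm, and the citric acid buffer prevents base-induced aromatisation.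

Step 6
Reactants: 11 ethyl (3aS,4S,5R,7aS)-4,5-dihydroxy-2-oxo-7-(trifluoromethylsulfonyloxy)-2,3,3a,4,5,7a-hexahydro-1-benzofuran-6-carboxylate; 12 hept-1-yne
Product: 14 ethyl (3aS,4S,5R,7aS)-7-[(1E)-hept-1-en-1-yl]-4,5-dihydroxy-2-oxo-2,3,3a,4,5,7a-hexahydro-1-benzofuran-6-carboxylate, via heptenyl boronate 13 (not isolated)
Conditions: 12, HBpin, Cp2ZrHCl (5 mol %), Et3N (5 mol %), neat, 60 °C; then 11, PdCl2(dppf) (5 mol %), K3PO4, THF/H2O, 40 °C; work-up at pH 4
Reagents that add atoms: none
Why: Zr-catalysed syn-hydroboration gives only the (E)-alkenylboronate, and Suzuki–Miyaura coupling of the very reactive β-triflyloxy enoate proceeds with retention at both partners and tolerates the free diol; any lactone opened or shifted to O4 by base recloses at work-up or converges in step 8.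

Step 7
Reactants: 14 ethyl (3aS,4S,5R,7aS)-7-[(1E)-hept-1-en-1-yl]-4,5-dihydroxy-2-oxo-2,3,3a,4,5,7a-hexahydro-1-benzofuran-6-carboxylate
Product: 15 (3aS,4S,5R,7aS)-7-[(1E)-hept-1-en-1-yl]-6-(hydroxymethyl)-2,3,3a,4,5,7a-hexahydro-1-benzofuran-2,4,5-triol (lactol, anomer mixture)
Conditions: DIBAL-H (6.5 equiv), CH2Cl2/THF, −78 °C; MeOH, aq Rochelle salt
Reagents that add atoms: none
Why: In this DIBAL-H reduction the γ-lactone stops at the cold-stable aluminium lactolate, while the conjugated ester collapses to the enal and is reduced 1,2 to the allylic alcohol; the two OH groups only consume hydride, and no stereocentre is affected.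

Step 8
Reactants: 15 (3aS,4S,5R,7aS)-7-[(1E)-hept-1-en-1-yl]-6-(hydroxymethyl)-2,3,3a,4,5,7a-hexahydro-1-benzofuran-2,4,5-triol; 16 methyl 2-bromopropanoate
Product: 20 pestallic acid P, via phosphonium salt 17 (not isolated), via ylide 18 (not isolated), via methyl ester 19 (not isolated)
Conditions: 16, PPh3, MeCN, 70 °C; K2CO3; then 15, 50 °C; then LiOH, H2O, rt; 1 M HCl to pH 4, 0 °C
Reagents that add atoms: lithium hydroxide [Li+].[OH-]
Why: The Wittig reaction of the stabilised α-methyl ylide with the open hydroxy-aldehyde form of the unprotected lactol gives the (E)-trisubstituted enoate and frees C6–OH, the α-methyl group disfavours oxa-Michael closure, and mild saponification in the same flask gives the acid without touching the acid-sensitive allylic alcohols.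

## Compound list
1 | (1S,4S)-bicyclo[2.2.1]hept-5-en-2-one | O=C1C[C@H]2C=C[C@@H]1C2 | starting material
2 | (1S,5S)-2-oxabicyclo[3.2.1]oct-6-en-3-one | O=C1C[C@H]2C=C[C@H](C2)O1 | intermediate
3 | 2-[(1S,4S)-4-hydroxycyclopent-2-en-1-yl]acetic acid (cis) | O[C@@H]1C=C[C@H](CC(=O)O)C1 | intermediate
4 | 2-[(1S)-4-oxocyclopent-2-en-1-yl]acetic acid | O=C1C=C[C@H](CC(=O)O)C1 | intermediate
5 | trimethylsilyl 2-[(1S)-3-(trimethylsilyloxy)cyclopenta-2,4-dien-1-yl]acetate | C[Si](C)(C)OC1=C[C@@H](CC(=O)O[Si](C)(C)C)C=C1 | intermediate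
6 | 2-[(1S,5R)-5-iodo-4-oxocyclopent-2-en-1-yl]acetic acid (I trans to the arm) | O=C1C=C[C@H](CC(=O)O)[C@H]1I | intermediate
7 | (3aS,6aS)-3,3a-dihydro-2H-cyclopenta[b]furan-2,6(6aH)-dione (cis-fused enone-lactone) | O=C1C=C[C@@H]2CC(=O)O[C@H]12 | intermediate
8 | ethyl diazoacetate | CCOC(=O)C=[N+]=[N-] | starting material
9 | ethyl (3aS,7aS)-7-hydroxy-2-oxo-2,3,3a,7a-tetrahydro-1-benzofuran-6-carboxylate (enol form of the β-keto ester) | OC1=C(C(=O)OCC)C=C[C@@H]2CC(=O)O[C@H]12 | intermediate
10 | ethyl (3aS,7aS)-2-oxo-7-(trifluoromethylsulfonyloxy)-2,3,3a,7a-tetrahydro-1-benzofuran-6-carboxylate | O=S(=O)(OC1=C(C(=O)OCC)C=C[C@@H]2CC(=O)O[C@H]12)C(F)(F)F | intermediate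
11 | ethyl (3aS,4S,5R,7aS)-4,5-dihydroxy-2-oxo-7-(trifluoromethylsulfonyloxy)-2,3,3a,4,5,7a-hexahydro-1-benzofuran-6-carboxylate | O=S(=O)(OC1=C(C(=O)OCC)[C@@H](O)[C@@H](O)[C@@H]2CC(=O)O[C@H]12)C(F)(F)F | intermediate
12 | hept-1-yne | CCCCCC#C | starting material
13 | 2-[(1E)-hept-1-en-1-yl]-4,4,5,5-tetramethyl-1,3,2-dioxaborolane | CCCCC/C=C/B1OC(C)(C)C(C)(C)O1 | intermediate
14 | ethyl (3aS,4S,5R,7aS)-7-[(1E)-hept-1-en-1-yl]-4,5-dihydroxy-2-oxo-2,3,3a,4,5,7a-hexahydro-1-benzofuran-6-carboxylate | CCCCC/C=C/C1=C(C(=O)OCC)[C@@H](O)[C@@H](O)[C@@H]2CC(=O)O[C@H]12 | intermediate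
15 | (3aS,4S,5R,7aS)-7-[(1E)-hept-1-en-1-yl]-6-(hydroxymethyl)-2,3,3a,4,5,7a-hexahydro-1-benzofuran-2,4,5-triol (lactol, both anomers) | CCCCC/C=C/C1=C(CO)[C@@H](O)[C@@H](O)[C@@H]2CC(O)O[C@H]12 | intermediate
16 | methyl 2-bromopropanoate (racemic) | COC(=O)C(C)Br | starting material
17 | (1-methoxy-1-oxopropan-2-yl)triphenylphosphonium bromide | COC(=O)C(C)[P+](c1ccccc1)(c1ccccc1)c1ccccc1.[Br-] | intermediate
18 | methyl 2-(triphenylphosphoranylidene)propanoate | COC(=O)C(C)=P(c1ccccc1)(c1ccccc1)c1ccccc1 | intermediate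
19 | methyl (2E)-4-[(1R,2S,5R,6S)-3-[(1E)-hept-1-en-1-yl]-2,5,6-trihydroxy-4-(hydroxymethyl)cyclohex-3-en-1-yl]-2-methylbut-2-enoate | CCCCC/C=C/C1=C(CO)[C@@H](O)[C@@H](O)[C@H](C/C=C(\C)C(=O)OC)[C@@H]1O | intermediate
20 | pestallic acid P, (2E)-4-[(1R,2S,5R,6S)-3-[(1E)-hept-1-en-1-yl]-2,5,6-trihydroxy-4-(hydroxymethyl)cyclohex-3-en-1-yl]-2-methylbut-2-enoic acid | CCCCC/C=C/C1=C(CO)[C@@H](O)[C@@H](O)[C@H](C/C=C(\C)C(=O)O)[C@@H]1O | target

## Step count and risks
Total step count: 8. Longest linear sequence: 8 (1 → 20; compounds 8, 12 and 16 enter directly).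

**Step 4 (the proposed new step).** Three things could go wrong. Ethyl diazoacetate may attack the enone C=C bond, C6 may migrate in part, or 9 may aromatise under BF3. The fallback sets out from 7 and comes back at 9.
- Ethyl lithiodiazoacetate (8, LDA, THF, −78 °C) is added 1,2 to the ketone from the convex face. This gives ethyl 2-diazo-2-[(3aS,6S,6aS)-6-hydroxy-2-oxo-3,3a,6,6a-tetrahydro-2H-cyclopenta[b]furan-6-yl]acetate F1.
- Rh2(OAc)4 (1 mol %, CH2Cl2, rt) converts F1 under neutral conditions, through the rhodium carbenoid and a 1,2-alkenyl shift, into 9.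
- 9 is then triflated as before to 10. Both operations are the known two-stage homologation of ketones.

**Step 7.** The hindered dienoate may need warming, at which point the lactolate is over-reduced. The fallback changes the order of events; it sets out from 11 and comes back at 19.
- DIBAL-H at −78 °C on 11 acts on an ester that is activated by OTf and not shielded by the heptenyl group. It gives the C1-triflate lactol (3aS,4S,5R,7aS)-2,4,5-trihydroxy-6-(hydroxymethyl)-2,3,3a,4,5,7a-hexahydro-1-benzofuran-7-yl triflate F2.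
- Wittig reaction with 18 gives the C1-triflate analogue of ester 19, F3.
- Suzuki coupling of F3 with 13 installs the heptenyl group last and delivers 19, which is saponified to 20.

**Step 3.** The α′-iodo enone may decompose, or the displacement may be slow. The fallback sets out from 4 and comes back at 7.
- The silyl dienol ether 5 is oxidised with dimethyldioxirane at −78 °C (Rubottom oxidation, attack anti to the arm).
- Aqueous work-up gives 2-[(1S,5R)-5-hydroxy-4-oxocyclopent-2-en-1-yl]acetic acid F4, with OH trans to the arm.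
- Intramolecular Mitsunobu lactonisation (PPh3, DIAD, THF, 0 °C) closes F4 to 7 with inversion at C6.

## Further compounds
F1 | step 4 | ethyl 2-diazo-2-[(3aS,6S,6aS)-6-hydroxy-2-oxo-3,3a,6,6a-tetrahydro-2H-cyclopenta[b]furan-6-yl]acetate | CCOC(=O)C(=[N+]=[N-])[C@@]1(O)C=C[C@@H]2CC(=O)O[C@H]12
F2 | step 7 | (3aS,4S,5R,7aS)-2,4,5-trihydroxy-6-(hydroxymethyl)-2,3,3a,4,5,7a-hexahydro-1-benzofuran-7-yl trifluoromethanesulfonate | O=S(=O)(OC1=C(CO)[C@@H](O)[C@@H](O)[C@@H]2CC(O)O[C@H]12)C(F)(F)F
F3 | step 7 | C1-triflate analogue of ester 19 (OTf in place of heptenyl) | O=S(=O)(OC1=C(CO)[C@@H](O)[C@@H](O)[C@H](C/C=C(\C)C(=O)OC)[C@@H]1O)C(F)(F)F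
F4 | step 3 | 2-[(1S,5R)-5-hydroxy-4-oxocyclopent-2-en-1-yl]acetic acid | O=C1C=C[C@H](CC(=O)O)[C@H]1O
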